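The numbers of this flask belong to no real substance; no experiment stands behind them.

It is tempting to read the large binding rate constants of this flask as speed, yet a complex that forms need not go on, so we follow one enzyme molecule round its cycle and ask for its chances at each fork.

starting material 0.050 M; second substrate 0.100 M; scavenger 0.0750 M; free enzyme 44 µM; time 15 h

    second complex → free enzyme + target (k1 = 1600 h⁻¹)
    first complex ⇌ loaded enzyme + first product (K2 = 0.062 M, k2 = 110 h⁻¹)
    starting material + free enzyme ⇌ first complex (K3 = 17 L mol⁻¹, k3 = 2.1 × 10⁵ L mol⁻¹ h⁻¹)
    second substrate + first product ⇌ idle adduct, settled at all times (K4 = 22 L mol⁻¹)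
    second substrate + loaded enzyme ⇌ second complex (K5 = 4.0 L mol⁻¹, k5 = 3.3 × 10⁵ L mol⁻¹ h⁻¹)
    scavenger + first product → scavenged by-product (k6 = 270 L mol⁻¹ h⁻¹)

- for first product the idle adduct is counted in
- run time (flask): 15 h

* part of the starting material that has reacted at 15 h
* share of free second substrate in free second substrate and idle adduct together, at 15 h

A first complex goes on with chance 0.883%, its forward exit over both exits, and a second complex goes on with chance 1.90%. At the charge, free enzyme therefore waits 0.0108 h for a capture that passes, first complex takes 0.00909 h to split, loaded enzyme waits 0.00159 h, and second complex takes 6.25 × 10⁻⁴ h. Their sum, 0.0221 h, is the turn time, the mean time of one cycle, and each enzyme form holds the share of the catalyst that its wait holds of the turn time.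

Which constants must we know well? The splitting constant of first complex enters 90.0% of the turn time at the charge, through the waits of free enzyme and first complex, the rate-limiting stretch. The binding equilibrium constant enters 48.4%, the binding rate constant about 0.432%, and the second half of the cycle 10.0%. The scavenger holds c(first product), the idle adduct not counted, near 9.83 × 10⁻⁵ M, so loaded enzyme returns with chance 0.0278%.

Summing the turn time as c(starting material) and c(second substrate) fall, we find that half conversion needs 15.06 h. The turn time there is 0.0334 h, so at 15 h we expect 49.8% of the starting material reacted and a free share of second substrate of 99.8%.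

The forecast gave 49.8% (47% to 52%) and 99.8% (99.7% to 99.8%), taking the cycle as “limited mainly by step 2 with partial saturation by starting material”. The simulation gives 49.8% and 99.8%.

In this flask the cycle ran throughout while scavenger was present, and 67.1% of its charge remained at 15.0 h. Starting material stood at 72.5% at 7.50 h and 50.2% at 15.0 h, with free enzyme, the resting state, rising to 64.5%, more than first complex at 27.3%. The turn time's share for loaded enzyme at half conversion is 6.35%, and this flask held 6.37% at 15.0 h. In the neighbour charged with 0.025 M of second substrate, the amounts left at 15.0 h give a turn time of 0.0527 h, with 48.7% for loaded enzyme, and that neighbour held 48.6%.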